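## Structural features

The target is a pentasubstituted benzene: in benzoic acid numbering C1 carries CO2H, C2 and C4 carry OH, C3 is the only ring C–H, C5 carries CH3 and C6 carries a saturated 13-methyltetradecyl chain (twelve methylenes ending in an isopropyl group). There is one ring, no stereocentre and no unsaturation outside the arene, so the chain is a spectator and the problem is the regiochemistry of five different substituents on contiguous ring carbons. The fragile elements are the β-resorcylic acid unit, which loses CO2 on heating or in strong acid, and the electron-rich resorcinol nucleus, which is easily halogenated or oxidised at C3. The real difficulty is therefore to set the contiguous CH3/chain/CO2H/OH array without ambiguity and to create the acid late and mildly. The key step uses the 1,3-relationship of the two oxygens: C2 and its oxygen can come from carbon monoxide and the C4 oxygen from a migrating acyloxy group. That leaves C3–C4–C5–C6–C1 as a five-carbon enyne in which C3≡C4 is a terminal alkyne, C5 is a tertiary carbinol carbon bearing the methyl group, and C6=C1 is a 1,1-disubstituted alkene bearing the chain on C6. C1 then emerges as C–H, ortho to the C2 hydroxyl and para to the C4 oxygen, which is where electrophilic formylation of a resorcinol is directed.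

## Logic of the disconnections

19 ⇒ 18. No ring bond is cut; the C1 carboxyl group is taken back to a formyl group. The acid is the most fragile function, so it is made last, and 18 is a stable hydrogen-bonded hydroxy aldehyde. The forward step must oxidise CHO to CO2H at room temperature and mildly acidic pH without touching two free phenols or the open C3 position.

18 ⇒ 16. The bond between C1 and its formyl carbon is cut. C1 is ortho to the C2 hydroxyl and para to the C4 hydroxyl, and the one-carbon unit comes from a cheap formamide, so 16 carries no carbonyl group at all. The forward step must attack C1 and not C3, and only once; the iminium salt 17 is hydrolysed in the work-up.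

16 ⇒ 15. Only the acyl–oxygen bond at the C4 oxygen is involved. The monoester is what the ring-forming step delivers, and removing it first gives the fully activated resorcinol for the formylation. The forward step is a transesterification of an aryl ester, run without air because 16 is electron-rich.

15 ⇒ 13 + 14. Ring bonds C2–C3 and C1–C2 are cut and the acetoxy group is moved back from C4 to C5. This turns a pentasubstituted arene into an acyclic enyne and a one-carbon gas, so every ring position is fixed by chain connectivity and 13 can be used as the racemate. The forward step needs a 1,2- and not a 1,3-acyloxy shift, capture of 14 before the carbene closes onto the alkene, and a cis arrangement of C3 and C6 across the new C4=C5 bond.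

13 ⇒ 12. The acyl–oxygen bond of the tertiary ester is cut. The ester serves only as the migrating group; the smallest acyl group is kept because it goes onto a hindered tertiary alcohol under nucleophilic catalysis and comes off again under the mildest conditions. The forward acylation must be free of acid so that the allylic and propargylic tertiary alcohol does not ionise.

12 ⇒ 8 + 9. The C5–C6 bond (carbinol carbon to alkene carbon) and the alkyne C–Si bond are cut. This gives a four-carbon ketone that already holds the alkyne and the C5 methyl group, and an alkenyl bromide that holds the chain. The alkenyl nucleophile is the magnesium compound 10, made with magnesium metal, which avoids a pyrophoric alkyllithium. The silyl group of 11 is removed in the same flask, so one operation replaces two. The forward step needs 1,2-addition to an enolisable ynone; the silyl group blocks conjugate addition and masks the acidic alkyne hydrogen.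

8 ⇒ 5 + 6. The bond between the allylic carbon and the chain (C3–C4 of 8) is cut. 6 is a three-carbon unit whose allylic and vinylic bromides differ widely in reactivity, and 5 is a plain primary bromide that becomes 7. The forward step must substitute only the allylic position.

5 ⇒ 4. The C–Br bond is traced back to C–OH. The forward step is a clean substitution at an unhindered primary carbon.

4 ⇒ 1 + 2. The bond between C11 and C12 of 4 is cut, which introduces the isopropyl end by one sp3–sp3 coupling of two bulk chemicals. The hydroxyl group needs no protection because it travels as the alkoxide 3. The forward step needs an excess of 2 and a coupling that is faster than elimination or homocoupling.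

## Other disconnections considered

Alternative 1: The cut is the C1–C6 ring bond, which unfolds the ring into a linear tetraketide that already contains the carboxyl carbon. In the forward sense 2,2-dimethyl-6-(3,17-dimethyl-2,4-dioxooctadecyl)-4H-1,3-dioxin-4-one A1 would be heated with phenylmethanol A2. Cycloreversion of A1 would unmask an acylketene, which A2 would trap as benzyl 6,20-dimethyl-3,5,7-trioxohenicosanoate A3. Mild base would then let the future C1 carbanion of A3 add to the future C6 ketone, and dehydration would give benzyl 2,4-dihydroxy-5-methyl-6-(13-methyltetradecyl)benzoate A4.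
- In its favour: the carboxyl position is fixed by connectivity, no electrophilic substitution or oxidation is needed on the electron-rich arene, and neutral hydrogenolysis of A4 would finish the synthesis in one step. On end-game length (one step against three) and on regiochemical certainty at C1 this alternative is the better plan.
- Against it here: A1 contains a 2-methyl-1,3-diketone that has to be built by C-acylation of a dioxinone enolate plus a separate C-methylation, both open to O- versus C-selectivity problems. A3 has several enolisable sites, could close through oxygen to a pyranone or fragment by retro-Claisen cleavage, and its C6 ketone is flanked by the branched C5 and the long chain.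
- Comparison: both plans fix the ring positions through an open-chain precursor and reach the arene oxidation level directly. The alternative rests on ionic polycarbonyl chemistry that is sensitive to base and temperature; the chosen plan rests on a neutral metal-catalysed cascade with a hindered tertiary ester. The chain has to be made in either case, so the total step count should be about equal, with more storable intermediates in the chosen plan.

Alternative 2: The cuts are C5–C6 and C3–C4, and the ring is assembled at the cyclohexanedione oxidation level. Methyl 2-acetyl-16-methylheptadec-2-enoate A5 would take up 1-methoxy-1-(trimethylsilyloxy)prop-1-ene A6 in a TiCl4-promoted Mukaiyama–Michael addition, in which the nucleophilic carbon of A6 becomes C5 and bonds to C6. NaOCH3 added to the same flask would then close C3–C4 by Dieckmann condensation to methyl 5-methyl-6-(13-methyltetradecyl)-2,4-dioxocyclohexane-1-carboxylate A7, a mixture of diastereomers. Dehydrogenation of A7 to methyl 2,4-dihydroxy-5-methyl-6-(13-methyltetradecyl)benzoate A8 and ester hydrolysis would follow.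
- In its favour: A5 and A6 are joined by classical, inexpensive chemistry with no toxic gas and no precious metal, and all ring carbons plus the carboxyl carbon arrive in one flask. A6 is a simple silyl ketene acetal that needs no chain-building effort. On reagent hazard and cost this alternative is better than the chosen plan. The stereochemistry of A7 is irrelevant because aromatisation erases it.
- Against it here: A7 is below the arene oxidation level, and the halogenation–dehydrohalogenation normally used to aromatise could also attack C3 of A8. The ester of A8 sits between the chain and a hydrogen-bonded hydroxyl, so saponification would need forcing base, under which the acid is liable to decarboxylate. Making A5 costs the same chain-building effort as the chosen plan.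
- Comparison: both plans place every substituent unambiguously and the step counts should be about equal. The alternative must oxidise a saturated ring and then unmask a hindered ester, whereas the chosen plan forms the arene directly and frees the acid under buffered conditions.

Alternative 3: The cuts are C1–C2 and C5–C6 in a [4+2] sense. 1-Methoxy-4-methyl-3-(trimethylsilyloxy)cyclohexa-1,3-diene A9 and methyl 16-methylheptadec-2-ynoate A10 would combine on heating to methyl 1-methoxy-4-methyl-3-(13-methyltetradecyl)-5-(trimethylsilyloxy)bicyclo[2.2.2]octa-2,5-diene-2-carboxylate A11. A11 would then lose its saturated two-carbon bridge by cycloreversion to give methyl 2-methoxy-5-methyl-6-(13-methyltetradecyl)-4-(trimethylsilyloxy)benzoate A12.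
- In its favour: A9 and A10 are fragments of similar size that are joined late, the regiochemistry follows from the polarisation of A9, the carboxyl group is present in A10 from the start, and the two oxygens emerge differentiated in A12. On convergence and on regiocontrol at C1 this alternative is better than the chosen plan.
- Against it here: A10 is a β-alkyl ynoate and therefore a sluggish dienophile, and the bond-forming terminus of A9 that carries the methyl group is fully substituted. Prolonged heating well above 150 °C is to be expected, where A9 can isomerise or lose its silyl group. A12 still needs cleavage of an aryl methyl ether and hydrolysis of a hindered methyl ester, both harsh for a decarboxylation-prone acid. The key step also discards two carbons and a silyl group, whereas the chosen key step incorporates every atom of both partners.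
- Comparison: step counts should be about equal and each plan has one demanding step. The risk of the alternative lies in thermal reactivity and the deprotections; that of the chosen plan lies in a hindered tertiary ester and a late formylation.

Key step: step 6

Remark on the chemistry: 11, 12 and 13 are carried as racemates because their single stereocentre becomes the sp2 carbon C5 in step 6; ring positions are quoted in the benzoic acid numbering of 19 throughout.

## Route

Step 1
Reactants: 1 11-bromoundecan-1-ol; 2 isopropylmagnesium bromide
Product: 4 12-methyltridecan-1-ol, via bromomagnesium 11-bromoundecan-1-olate 3 (not isolated)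
Conditions: 2 (2.6 equiv), Li2CuCl4 (3 mol%), THF, −20 °C → rt; aq NH4Cl
Reagents that add atoms: none
Why: The first equivalent of 2 converts the hydroxyl into the alkoxide 3, and a copper-catalysed Kochi-type sp3–sp3 coupling of the primary bromide with the secondary Grignard reagent then installs the isopropyl terminus; primary bromides are the best electrophiles for this coupling.

Step 2
Reactants: 4 12-methyltridecan-1-ol
Product: 5 1-bromo-12-methyltridecane
Conditions: CBr4, PPh3, CH2Cl2, 0 °C → rt
Reagents that add atoms: tetrabromomethane, BrC(Br)(Br)Br
Why: Appel bromination; the oxyphosphonium intermediate is displaced by bromide in an SN2 reaction at an unhindered primary carbon, with nothing else in the molecule to interfere.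

Step 3
Reactants: 5 1-bromo-12-methyltridecane; 6 2,3-dibromoprop-1-ene
Product: 8 2-bromo-15-methylhexadec-1-ene, via 12-methyltridecylmagnesium bromide 7 (not isolated)
Conditions: Mg, THF, 45 °C; then 6 (1.2 equiv), CuI (5 mol%), THF, −10 °C → rt
Reagents that add atoms: none
Why: Grignard formation followed by copper-catalysed allylic substitution; only the allylic C–Br bond of 6 reacts (SN2 and SN2' attack give the same product), and the vinylic bromide is inert under these conditions.

Step 4
Reactants: 8 2-bromo-15-methylhexadec-1-ene; 9 4-(trimethylsilyl)but-3-yn-2-one
Product: 12 3,17-dimethyl-4-methylideneoctadec-1-yn-3-ol (racemic), via alkenylmagnesium bromide 10 (not isolated), via silylated alkynol 11 (not isolated)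
Conditions: Mg (I2-activated), THF, 50 °C; then 9, LaCl3·2LiCl (0.3 equiv), THF, −40 → 0 °C; then MeOH, K2CO3, rt, same flask; aq NH4Cl
Reagents that add atoms: none
Why: The alkenyl Grignard reagent adds 1,2 to the ynone (the silyl group blocks conjugate addition and masks the alkyne C–H, the lanthanum salt suppresses enolisation), and base-mediated methanolysis of the C(sp)–Si bond then frees the terminal alkyne; the new stereocentre forms as a racemate and is erased in step 6.

Step 5
Reactants: 12 3,17-dimethyl-4-methylideneoctadec-1-yn-3-ol (racemic)
Product: 13 3,17-dimethyl-4-methylideneoctadec-1-yn-3-yl acetate (racemic)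
Conditions: Ac2O, Et3N, DMAP (0.2 equiv), CH2Cl2, rt → 40 °C
Reagents that add atoms: acetic anhydride, CC(=O)OC(C)=O
Why: DMAP-catalysed acylation through the N-acetylpyridinium ion, the standard way to esterify a tertiary propargylic alcohol; the basic medium avoids ionisation or Meyer–Schuster rearrangement of the allylic and propargylic carbinol.

Step 6
Reactants: 13 3,17-dimethyl-4-methylideneoctadec-1-yn-3-yl acetate (racemic); 14 carbon monoxide
Product: 15 5-hydroxy-2-methyl-3-(13-methyltetradecyl)phenyl acetate
Conditions: [RhCl(CO)2]2 (5 mol%), 14 (10 bar), CH2Cl2, 80 °C, autoclave
Reagents that add atoms: none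
Why: Monovalent rhodium coordinates the terminal alkyne of 13, the acetate carbonyl oxygen attacks the internal alkyne carbon (future C4) anti to the metal, and opening of the five-membered acyloxonium completes a 1,2-acyloxy shift that leaves a rhodium carbene on the former terminal carbon (C3) and a new C4=C5 double bond. Migratory insertion of 14 into the carbene forms C2–C3 and gives a dienylketene, free or still bound to rhodium. The benzene ring then closes between the ketene carbon C2 and the unsubstituted methylene terminus C1 by a 6π-electrocyclisation (equivalently, reductive elimination from a six-membered rhodacycle), and the cyclohexadienone tautomerises to the phenol, so aromatisation drives the sequence. The closest known reaction type is the rhodium-catalysed carbonylative [5+1] benzannulation of 3-acyloxy-1,4-enynes to resorcinol monoesters, applied here to a tertiary ester next to a 1,1-disubstituted alkene. No stereocentre is formed, and the one in 13 is erased when C5 becomes aromatic. Three selectivities are needed: the 1,2-shift must win over the 1,3-shift, which the unsubstituted alkyne terminus secures because it cannot stabilise positive charge; 14 must be captured before the vinyl carbene closes onto the alkene, which CO pressure and the carbonyl-rich catalyst favour; and C3 and C6 must be cis across C4=C5, which the reversibility of the acyloxy shift provides by returning the unproductive isomer. The linear connectivity C3–C4–C5–C6–C1 then fixes hydroxyl at C2, hydrogen at C3, acetoxy at C4, methyl at C5, the chain at C6 and hydrogen at C1.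

Step 7
Reactants: 15 5-hydroxy-2-methyl-3-(13-methyltetradecyl)phenyl acetate
Product: 16 4-methyl-5-(13-methyltetradecyl)benzene-1,3-diol
Conditions: K2CO3, MeOH (degassed), rt, N2; dilute aq HCl
Reagents that add atoms: none
Why: Base-catalysed transesterification of an aryl acetate, fast because phenoxide is a good leaving group; exclusion of air protects the electron-rich resorcinol.

Step 8
Reactants: 16 4-methyl-5-(13-methyltetradecyl)benzene-1,3-diol
Product: 18 2,4-dihydroxy-5-methyl-6-(13-methyltetradecyl)benzaldehyde, via aryl iminium chloride 17 (not isolated)
Conditions: POCl3 (1.3 equiv), DMF, MeCN, 0 °C → rt; then H2O, 50 °C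
Reagents that add atoms: N,N-dimethylformamide, CN(C)C=O; water, O
Why: Vilsmeier–Haack formylation; the chloroiminium electrophile attacks C1, which is para to the C4 hydroxyl and ortho to the C2 hydroxyl, in preference to C3 between the two hydroxyls, as is usual for 5-alkylresorcinols, and hydrolysis of 17 gives the hydrogen-bonded aldehyde.

Step 9
Reactants: 18 2,4-dihydroxy-5-methyl-6-(13-methyltetradecyl)benzaldehyde
Product: 19 2,4-dihydroxy-5-methyl-6-(13-methyltetradecyl)benzoic acid
Conditions: NaClO2 (1.5 equiv), NaH2PO4, DMSO/THF/H2O, 0 °C → rt; acidify to pH 3 at 0 °C
Reagents that add atoms: sodium chlorite, [Na+].[O-]Cl=O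
Why: Lindgren–Pinnick chlorite oxidation; chlorous acid adds to the aldehyde and fragments to the acid and hypochlorous acid, which the large excess of DMSO reduces before it can chlorinate C3, and the buffered room-temperature medium avoids decarboxylation.

## Compound list

1 | 11-bromoundecan-1-ol | OCCCCCCCCCCCBr | starting material
2 | isopropylmagnesium bromide | CC(C)[Mg]Br | starting material
3 | bromomagnesium 11-bromoundecan-1-olate | BrCCCCCCCCCCCO[Mg]Br | intermediate
4 | 12-methyltridecan-1-ol | CC(C)CCCCCCCCCCCO | intermediate
5 | 1-bromo-12-methyltridecane | CC(C)CCCCCCCCCCCBr | intermediate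
6 | 2,3-dibromoprop-1-ene | C=C(Br)CBr | starting material
7 | 12-methyltridecylmagnesium bromide | CC(C)CCCCCCCCCCC[Mg]Br | intermediate
8 | 2-bromo-15-methylhexadec-1-ene | C=C(Br)CCCCCCCCCCCCC(C)C | intermediate
9 | 4-(trimethylsilyl)but-3-yn-2-one | CC(=O)C#C[Si](C)(C)C | starting material
10 | (15-methylhexadec-1-en-2-yl)magnesium bromide | C=C([Mg]Br)CCCCCCCCCCCCC(C)C | intermediate
11 | 3,17-dimethyl-4-methylidene-1-(trimethylsilyl)octadec-1-yn-3-ol (racemic) | C[Si](C)(C)C#CC(C)(O)C(=C)CCCCCCCCCCCCC(C)C | intermediate
12 | 3,17-dimethyl-4-methylideneoctadec-1-yn-3-ol (racemic) | C#CC(C)(O)C(=C)CCCCCCCCCCCCC(C)C | intermediate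
13 | 3,17-dimethyl-4-methylideneoctadec-1-yn-3-yl acetate (racemic) | C#CC(C)(OC(C)=O)C(=C)CCCCCCCCCCCCC(C)C | intermediate
14 | carbon monoxide | [C-]#[O+] | starting material
15 | 5-hydroxy-2-methyl-3-(13-methyltetradecyl)phenyl acetate | CC(=O)Oc1cc(O)cc(CCCCCCCCCCCCC(C)C)c1C | intermediate
16 | 4-methyl-5-(13-methyltetradecyl)benzene-1,3-diol | Cc1c(O)cc(O)cc1CCCCCCCCCCCCC(C)C | intermediate
17 | N-{[2,4-dihydroxy-5-methyl-6-(13-methyltetradecyl)phenyl]methylidene}-N-methylmethanaminium chloride | Cc1c(O)cc(O)c(C=[N+](C)C)c1CCCCCCCCCCCCC(C)C.[Cl-] | intermediate
18 | 2,4-dihydroxy-5-methyl-6-(13-methyltetradecyl)benzaldehyde | Cc1c(O)cc(O)c(C=O)c1CCCCCCCCCCCCC(C)C | intermediate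
19 | 2,4-dihydroxy-5-methyl-6-(13-methyltetradecyl)benzoic acid (no stereocentre) | Cc1c(O)cc(O)c(C(=O)O)c1CCCCCCCCCCCCC(C)C | target

## Step count and least certain steps

Total step count: 9. Longest linear sequence: 9 steps (1 → 19); 2, 6, 9 and 14 enter as purchased partners.

Step 6 (key step). The most likely failures are ionisation of the tertiary ester, whose carbinol carbon is both allylic and propargylic and can eliminate, and closure of the vinyl carbene onto the alkene before CO is taken up, which would give a five-membered ring. Both are made more likely by the congestion around C5. Higher CO pressure should help the second problem but not the first. Fallback: the resorcinol is reached by classical arene chemistry, setting out from 5 through its Grignard reagent 7 and returning at 16. Copper-catalysed coupling of 7 with purchased 1-(bromomethyl)-3,5-dimethoxybenzene (Li2CuCl4, THF) should give 1,3-dimethoxy-5-(13-methyltetradecyl)benzene F1. Vilsmeier–Haack formylation (POCl3, DMF, 80 °C), para to one methoxy group and next to the chain, should give 2,4-dimethoxy-6-(13-methyltetradecyl)benzaldehyde F2. Hydrogenolysis of the electron-rich benzylic carbonyl group (H2, Pd/C, AcOH) should give 1,5-dimethoxy-2-methyl-3-(13-methyltetradecyl)benzene F3. BBr3 in CH2Cl2 (−78 °C → rt) would cleave both methyl ethers and deliver 16. This replaces steps 3 to 7, at the price that the ring is bought and not built.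

Step 4. Magnesium insertion into the hindered 2-bromoalkene may be sluggish and accompanied by homocoupling, and the basic alkenyl reagent may enolise the methyl ketone instead of adding to it. Fallback with reversed polarity, from 8 and returning at 12. Suzuki coupling of 8 with purchased 2-(1-ethoxyethenyl)-4,4,5,5-tetramethyl-1,3,2-dioxaborolane (Pd(PPh3)4, K3PO4, dioxane/H2O, 80 °C) should give 2-ethoxy-16-methyl-3-methylideneheptadec-1-ene F4. Dilute HCl would hydrolyse the enol ether to 16-methyl-3-methylideneheptadecan-2-one F5, which should be used at once. Ethynylmagnesium bromide in THF (−78 → 0 °C) should then add 1,2 and give 12 directly, without a silyl group.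

Step 8. Attack at C3, a second formylation, or slow reaction at C1 because of the neighbouring chain would lower regiochemical purity; O-formylation of the free phenols would consume reagent. Fallback that installs the carboxyl carbon by halogenation and metalation, from 16 and returning at 19 (it also replaces step 9). O-Benzylation (BnBr, K2CO3, DMF) should give 1,5-bis(benzyloxy)-2-methyl-3-(13-methyltetradecyl)benzene F6, in which C3 is shielded by two benzyloxy groups. NBS in MeCN (0 °C) should brominate para to a benzyloxy group to give 1,5-bis(benzyloxy)-2-bromo-4-methyl-3-(13-methyltetradecyl)benzene F7. Bromine–lithium exchange (n-BuLi, THF, −78 °C) would give [2,4-bis(benzyloxy)-5-methyl-6-(13-methyltetradecyl)phenyl]lithium F8, and quenching with CO2 would give 2,4-bis(benzyloxy)-5-methyl-6-(13-methyltetradecyl)benzoic acid F9. Hydrogenolysis (H2, Pd/C, EtOAc, rt) would then give 19 under neutral conditions.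

Step 9. Ring chlorination at C3 by hypochlorous acid that escapes the scavenger, oxidative degradation of the free resorcinol, and decarboxylation during an acidic or warm work-up are the likely losses. Fallback with temporary deactivation of the ring, from 18 and returning at 19. Acetylation of both phenols (Ac2O, pyridine, DMAP) should give 4-formyl-6-methyl-5-(13-methyltetradecyl)benzene-1,3-diyl diacetate F10. Standard Pinnick oxidation (NaClO2, NaH2PO4, 2-methylbut-2-ene, t-BuOH/H2O) on the deactivated ring should give 2,4-diacetoxy-5-methyl-6-(13-methyltetradecyl)benzoic acid F11. Cold saponification (LiOH, THF/H2O, 0 °C) and careful acidification would then give 19.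

## Further compounds

F1 | step 6 | 1,3-dimethoxy-5-(13-methyltetradecyl)benzene | COc1cc(OC)cc(CCCCCCCCCCCCC(C)C)c1
F2 | step 6 | 2,4-dimethoxy-6-(13-methyltetradecyl)benzaldehyde | COc1cc(OC)c(C=O)c(CCCCCCCCCCCCC(C)C)c1
F3 | step 6 | 1,5-dimethoxy-2-methyl-3-(13-methyltetradecyl)benzene | COc1cc(OC)c(C)c(CCCCCCCCCCCCC(C)C)c1
F4 | step 4 | 2-ethoxy-16-methyl-3-methylideneheptadec-1-ene | CCOC(=C)C(=C)CCCCCCCCCCCCC(C)C
F5 | step 4 | 16-methyl-3-methylideneheptadecan-2-one | CC(=O)C(=C)CCCCCCCCCCCCC(C)C
F6 | step 8 | 1,5-bis(benzyloxy)-2-methyl-3-(13-methyltetradecyl)benzene | Cc1c(OCc2ccccc2)cc(OCc2ccccc2)cc1CCCCCCCCCCCCC(C)C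
F7 | step 8 | 1,5-bis(benzyloxy)-2-bromo-4-methyl-3-(13-methyltetradecyl)benzene | Cc1c(OCc2ccccc2)cc(OCc2ccccc2)c(Br)c1CCCCCCCCCCCCC(C)C
F8 | step 8 | [2,4-bis(benzyloxy)-5-methyl-6-(13-methyltetradecyl)phenyl]lithium | [Li]c1c(OCc2ccccc2)cc(OCc2ccccc2)c(C)c1CCCCCCCCCCCCC(C)C
F9 | step 8 | 2,4-bis(benzyloxy)-5-methyl-6-(13-methyltetradecyl)benzoic acid | Cc1c(OCc2ccccc2)cc(OCc2ccccc2)c(C(=O)O)c1CCCCCCCCCCCCC(C)C
F10 | step 9 | 4-formyl-6-methyl-5-(13-methyltetradecyl)benzene-1,3-diyl diacetate | Cc1c(OC(C)=O)cc(OC(C)=O)c(C=O)c1CCCCCCCCCCCCC(C)C
F11 | step 9 | 2,4-diacetoxy-5-methyl-6-(13-methyltetradecyl)benzoic acid | Cc1c(OC(C)=O)cc(OC(C)=O)c(C(=O)O)c1CCCCCCCCCCCCC(C)C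
A1 | alternative 1 | 2,2-dimethyl-6-(3,17-dimethyl-2,4-dioxooctadecyl)-4H-1,3-dioxin-4-one | CC(C)CCCCCCCCCCCCC(=O)C(C)C(=O)CC1=CC(=O)OC(C)(C)O1
A2 | alternative 1 | phenylmethanol | OCc1ccccc1
A3 | alternative 1 | benzyl 6,20-dimethyl-3,5,7-trioxohenicosanoate | CC(C)CCCCCCCCCCCCC(=O)C(C)C(=O)CC(=O)CC(=O)OCc1ccccc1
A4 | alternative 1 | benzyl 2,4-dihydroxy-5-methyl-6-(13-methyltetradecyl)benzoate | Cc1c(O)cc(O)c(C(=O)OCc2ccccc2)c1CCCCCCCCCCCCC(C)C
A5 | alternative 2 | methyl 2-acetyl-16-methylheptadec-2-enoate | COC(=O)C(C(C)=O)=CCCCCCCCCCCCCC(C)C
A6 | alternative 2 | 1-methoxy-1-(trimethylsilyloxy)prop-1-ene | CC=C(OC)O[Si](C)(C)C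
A7 | alternative 2 | methyl 5-methyl-6-(13-methyltetradecyl)-2,4-dioxocyclohexane-1-carboxylate (mixture of diastereomers) | COC(=O)C1C(=O)CC(=O)C(C)C1CCCCCCCCCCCCC(C)C
A8 | alternative 2 | methyl 2,4-dihydroxy-5-methyl-6-(13-methyltetradecyl)benzoate | COC(=O)c1c(O)cc(O)c(C)c1CCCCCCCCCCCCC(C)C
A9 | alternative 3 | 1-methoxy-4-methyl-3-(trimethylsilyloxy)cyclohexa-1,3-diene | COC1=CC(O[Si](C)(C)C)=C(C)CC1
A10 | alternative 3 | methyl 16-methylheptadec-2-ynoate | COC(=O)C#CCCCCCCCCCCCCC(C)C
A11 | alternative 3 | methyl 1-methoxy-4-methyl-3-(13-methyltetradecyl)-5-(trimethylsilyloxy)bicyclo[2.2.2]octa-2,5-diene-2-carboxylate (racemic) | COC(=O)C1=C(CCCCCCCCCCCCC(C)C)C2(C)CCC1(OC)C=C2O[Si](C)(C)C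
A12 | alternative 3 | methyl 2-methoxy-5-methyl-6-(13-methyltetradecyl)-4-(trimethylsilyloxy)benzoate | COC(=O)c1c(OC)cc(O[Si](C)(C)C)c(C)c1CCCCCCCCCCCCC(C)C
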